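## Retrosynthetic overview

1. Target ⇐ Rubottom oxidation/desilylation of a C1 silyl enol ether that already carries the C3, C6 and C8 angelates; this sets C2–OH and the C1 ketone last.
2. The cis-3,6-diol ⇐ O–O reduction of a 2,3-dioxabicyclo[2.2.2]octene formed by [4+2] cycloaddition of singlet oxygen to a 2-silyloxy-1,3-diene (key step; sets C3 and C6 together).
3. C4–O ⇐ an earlier singlet-oxygen [4+2] cycloaddition on the linear 1-silyloxy diene of (R)-carvone, which supplies the carbocycle and C5.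
4. Side chain ⇐ C8–C9 bond by opening a methyl (R)-glycidate-derived epoxide with the allyl Grignard reagent from the isopropenyl group; C8–O by SeO2 oxidation (ene/[2,3]) and 1,3-syn reduction; oxirane by displacement with inversion at C10.
5. Ring order: carbocycle bought → transient dioxabicycle across C1/C4 → oxirane C10–C11 → transient dioxabicycle across C3/C6.

Locants used below (kept from carvone): ring C1 (C=O), C2 (C–CH3), C3, C4, C5 (bears the side chain), C6; side chain C7 (attached to C5, carries the exocyclic CH2), C8, C9, C10, C11 (CMe2). Ang = (Z)-2-methylbut-2-enoyl; TBS = tert-butyldimethylsilyl; TMS = trimethylsilyl; TES = triethylsilyl.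

Assumption: metal enolates, alkoxides and boron or tin chelates that form and are consumed within one operation are treated as part of the reagent system and carry no number.

## Route

Step 1
Reactants: 1 (R)-(−)-carvone
Product: 2 linear TMS dienol ether of carvone [(5S)-2-methyl-5-(prop-1-en-2-yl)-1-(trimethylsilyloxy)cyclohexa-1,3-diene]
Conditions: MeMgBr (1.2 equiv), FeCl3 (5 mol %), Et2O, −20 °C; then Me3SiCl, Et3N, DMPU, 0 °C
Reagents that add atoms: chlorotrimethylsilane, C[Si](C)(C)Cl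
Why: Kharasch-type deprotonation, in which MeMgBr/FeCl3 acts as a base and removes a γ-hydrogen (C4) irreversibly to give the extended dienolate, followed by O-silylation to the linear 1-silyloxy-1,3-diene; C5 is untouched.

Step 2
Reactants: 2 linear TMS dienol ether of carvone
Product: 4 (4S,5R)-4-hydroxycarvone, via silyloxy endoperoxide 3 (not isolated)
Conditions: O2, visible light, tetraphenylporphyrin (1 mol %), CH2Cl2, −78 °C; then PPh3, −78 °C to rt; then aqueous citric acid, THF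
Reagents that add atoms: oxygen, O=O
Why: Singlet-oxygen [4+2] cycloaddition (hetero-Diels–Alder) onto the s-cis diene occurs anti to the isopropenyl group on the neighbouring C5, so the new C4–O bond is trans to C5 (4S), and PPh3 reduction with loss of the silyl hemiketal releases the γ-hydroxy enone.

Step 3
Reactants: 4 (4S,5R)-4-hydroxycarvone
Product: 5 4-O-TBS-(4S,5R)-4-hydroxycarvone
Conditions: t-BuMe2SiCl, imidazole, DMF, rt
Reagents that add atoms: tert-butyldimethylsilyl chloride, CC(C)(C)[Si](C)(C)Cl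
Why: Standard silylation of the secondary alcohol (silyl ether formation); no stereocentre is touched.

Step 4
Reactants: 5 4-O-TBS-(4S,5R)-4-hydroxycarvone
Product: 6 allylic chloride (4S,5R) [5-(3-chloroprop-1-en-2-yl) enone]
Conditions: Ca(OCl)2, solid CO2, CH2Cl2/H2O, 0 °C
Reagents that add atoms: calcium hypochlorite, [Ca+2].[O-]Cl.[O-]Cl
Why: Ene-type chlorination by HOCl generated in the flask attacks only the electron-rich 1,1-disubstituted alkene (the enone alkene is too electron-poor) and gives the transposed allylic chloride.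

Step 5
Reactants: 7 methyl (R)-glycidate
Product: 8 (R)-2-(oxiran-2-yl)propan-2-yl trimethylsilyl ether
Conditions: MeLi (2.1 equiv), Et2O, −78 °C; then Me3SiCl (2.2 equiv), −78 to 0 °C
Reagents that add atoms: methyllithium, [Li]C; chlorotrimethylsilane, C[Si](C)(C)Cl
Why: Twofold addition of MeLi to the ester at −78 °C is much faster than epoxide opening, and the tertiary alkoxide is capped in the same flask; the bought stereocentre is not involved.

Step 6
Reactants: 6 allylic chloride (4S,5R); 8 (R)-2-(oxiran-2-yl)propan-2-yl trimethylsilyl ether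
Product: 12 enone diol (4S,5R,10R), via TMS dienol ether 9 (not isolated), via allyl Grignard reagent 10 (not isolated), via coupled silyl ether 11 (not isolated)
Conditions: LiN(i-Pr)2, Me3SiCl (in situ), THF, −78 °C; activated Mg, THF, −20 °C; 8, CuI (10 mol %), −40 to 0 °C; then 0.5 M HCl, THF, 0 °C
Reagents that add atoms: none
Why: Kinetic enolisation/O-silylation masks the enone as its 2-silyloxydiene, Mg insertion gives the symmetrical 2-substituted allyl Grignard reagent, and CuI-catalysed SN2 opening of epoxide 8 at its CH2 end forms the C8–C9 bond and carries over the bought C10 configuration (10R); dilute acid then removes both TMS groups.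

Step 7
Reactants: 12 enone diol (4S,5R,10R)
Product: 14 C8 ketone (4S,5R,10R), via C8 allylic alcohol 13 (not isolated)
Conditions: SeO2 (0.5 equiv), t-BuOOH, CH2Cl2, rt; then MnO2, CH2Cl2, rt
Reagents that add atoms: selenium dioxide, O=[Se]=O; tert-butyl hydroperoxide, CC(C)(C)OO
Why: SeO2 allylic oxidation (ene reaction then [2,3]-sigmatropic rearrangement) hits the CH2 next to the only electron-rich alkene (C5–H is hindered and deactivated by C4–O, the enone alkene is inert), and MnO2 then oxidises only the allylic C8 alcohol.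

Step 8
Reactants: 14 C8 ketone (4S,5R,10R)
Product: 15 syn-8,10-triol (4S,5R,8S,10R)
Conditions: Et2BOMe, THF/MeOH (4:1), −78 °C; NaBH4, −78 °C; MeOH co-evaporation
Reagents that add atoms: none
Why: Narasaka–Prasad reduction, in which the diethylboron chelate between the C10 oxygen and the C8 carbonyl is attacked axially by borohydride to give the 1,3-syn diol (8S set by 10R), while the unchelated ring enone is left alone at −78 °C.

Step 9
Reactants: 15 syn-8,10-triol (4S,5R,8S,10R)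
Product: 17 hydroxy epoxide (4S,5R,8S,10S), via C10 tosylate 16 (not isolated)
Conditions: Bu2SnO (5 mol %), TsCl, Et3N, CH2Cl2, 0 °C; then K2CO3, MeOH, 0 °C
Reagents that add atoms: none
Why: Stannylene-catalysed tosylation selects the secondary oxygen of the 1,2-diol, and the tertiary alkoxide then closes the oxirane by intramolecular Williamson substitution (3-exo-tet) with inversion at C10 (10R to 10S), placing the oxirane oxygen anti to C8–OH.

Step 10
Reactants: 17 hydroxy epoxide (4S,5R,8S,10S)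
Product: 18 C8 angelate (4S,5R,8S,10S)
Conditions: angelic anhydride (1.5 equiv), LiN(SiMe3)2 (1.1 equiv), THF, −78 °C
Reagents that add atoms: angelic anhydride, C/C=C(/C)C(=O)OC(=O)/C(C)=C\C
Why: O-acylation of the lithium alkoxide, formed in the presence of the anhydride at −78 °C, installs the angelate without the nucleophilic catalysis that isomerises angelates to tiglates.

Step 11
Reactants: 18 C8 angelate (4S,5R,8S,10S)
Product: 19 TBS dienol ether (4S,5R,8S,10S)
Conditions: LiN(SiMe3)2, t-BuMe2SiCl, DMPU, THF, −78 °C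
Reagents that add atoms: tert-butyldimethylsilyl chloride, CC(C)(C)[Si](C)(C)Cl
Why: Kinetic deprotonation at C6 (α′) and O-silylation (silyl enol ether formation) give the cross-conjugated 2-silyloxy-1,3-diene needed for the second cycloaddition.

Step 12
Reactants: 19 TBS dienol ether (4S,5R,8S,10S)
Product: 21 cis-3,6-diol silyl enol ether (3S,4R,5S,6S,8S,10S), via C3/C6 endoperoxide 20 (not isolated)
Conditions: O2, visible light, tetraphenylporphyrin (1 mol %), CH2Cl2, −78 °C; then thiourea, MeOH, −78 to 0 °C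
Reagents that add atoms: oxygen, O=O
Why: Singlet-oxygen [4+2] cycloaddition across C3 and C6 takes place anti to the carbon side chain at C5 (the face that carries only the allylic C4 oxygen), so C3–O and C6–O are formed together and cis to each other (3S,6S), and thiourea reduces only the O–O bond.

Step 13
Reactants: 21 cis-3,6-diol silyl enol ether (3S,4R,5S,6S,8S,10S)
Product: 22 tris-angelate silyl enol ether (3S,4R,5S,6S,8S,10S)
Conditions: angelic anhydride (3 equiv), LiN(SiMe3)2 (2.2 equiv), THF, −78 °C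
Reagents that add atoms: angelic anhydride, C/C=C(/C)C(=O)OC(=O)/C(C)=C\C
Why: Twofold O-acylation of the dialkoxide at low temperature; the silyl enol ether and the oxirane are inert to these conditions.

Step 14
Reactants: 22 tris-angelate silyl enol ether (3S,4R,5S,6S,8S,10S)
Product: 25 target CNP0145026.1, via silyloxy epoxide 23 (not isolated), via C4 silyl ether 24 (not isolated)
Conditions: dimethyldioxirane, acetone/CH2Cl2, −78 to −20 °C; then HF·pyridine, pyridine, THF, 0 °C to rt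
Reagents that add atoms: dimethyldioxirane, CC1(C)OO1
Why: Rubottom oxidation, in which dimethyldioxirane epoxidises the silyl enol ether on the face opposite the two flanking allylic angelates, HF opens the silyloxy epoxide to the α-hydroxy ketone with C2–OH trans to C3–O (2S), and HF then removes the C4 silyl ether.

## Compound list

1 | (R)-(−)-carvone, (5R)-2-methyl-5-(prop-1-en-2-yl)cyclohex-2-en-1-one | C=C(C)[C@@H]1CC=C(C)C(=O)C1 | starting material
2 | (5S)-2-methyl-5-(prop-1-en-2-yl)-1-(trimethylsilyloxy)cyclohexa-1,3-diene | C=C(C)[C@@H]1C=CC(C)=C(O[Si](C)(C)C)C1 | intermediate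
3 | 6-methyl-8-(prop-1-en-2-yl)-1-(trimethylsilyloxy)-2,3-dioxabicyclo[2.2.2]oct-5-ene, O–O bridge (carvone C1 to C4) anti to the isopropenyl group | C=C(C)[C@@H]1[C@@H]2C=C(C)[C@@](O[Si](C)(C)C)(OO2)C1 | intermediate
4 | (4S,5R)-4-hydroxy-2-methyl-5-(prop-1-en-2-yl)cyclohex-2-en-1-one (trans-4-hydroxycarvone) | C=C(C)[C@@H]1[C@@H](O)C=C(C)C(=O)C1 | intermediate
5 | (4S,5R)-4-(tert-butyldimethylsilyloxy)-2-methyl-5-(prop-1-en-2-yl)cyclohex-2-en-1-one | C=C(C)[C@@H]1[C@@H](O[Si](C)(C)C(C)(C)C)C=C(C)C(=O)C1 | intermediate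
6 | (4S,5R)-4-(tert-butyldimethylsilyloxy)-5-(3-chloroprop-1-en-2-yl)-2-methylcyclohex-2-en-1-one | C=C(CCl)[C@@H]1[C@@H](O[Si](C)(C)C(C)(C)C)C=C(C)C(=O)C1 | intermediate
7 | methyl (2R)-oxirane-2-carboxylate (methyl (R)-glycidate) | COC(=O)[C@H]1CO1 | starting material
8 | trimethyl({2-[(2R)-oxiran-2-yl]propan-2-yl}oxy)silane | CC(C)(O[Si](C)(C)C)[C@H]1CO1 | intermediate
9 | C1 trimethylsilyl dienol ether of 6 (double bonds C1=C6 and C2=C3; 4S,5R) | C=C(CCl)[C@@H]1[C@@H](O[Si](C)(C)C(C)(C)C)C=C(C)C(O[Si](C)(C)C)=C1 | intermediate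
10 | allylmagnesium chloride from 9 (C8–MgCl; 4S,5R) | C=C(C[Mg]Cl)[C@@H]1[C@@H](O[Si](C)(C)C(C)(C)C)C=C(C)C(O[Si](C)(C)C)=C1 | intermediate
11 | coupled dienol ether (4S,5R,10R); C7 carries CH2–CH2–CH(OH)–C(CH3)2OSiMe3 | C=C([C@@H]1[C@@H](O[Si](C)(C)C(C)(C)C)C=C(C)C(O[Si](C)(C)C)=C1)CC[C@@H](O)C(C)(C)O[Si](C)(C)C | intermediate
12 | (4S,5R)-4-(tert-butyldimethylsilyloxy)-5-[(5R)-5,6-dihydroxy-6-methylhept-1-en-2-yl]-2-methylcyclohex-2-en-1-one (enone diol; 10R) | C=C([C@@H]1[C@@H](O[Si](C)(C)C(C)(C)C)C=C(C)C(=O)C1)CC[C@@H](O)C(C)(C)O | intermediate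
13 | C8 allylic alcohol of 12, mixture of C8 epimers (4S,5R,8RS,10R) | C=C([C@@H]1[C@@H](O[Si](C)(C)C(C)(C)C)C=C(C)C(=O)C1)C(O)C[C@@H](O)C(C)(C)O | intermediate
14 | (4S,5R)-4-(tert-butyldimethylsilyloxy)-5-[(5R)-5,6-dihydroxy-6-methyl-3-oxohept-1-en-2-yl]-2-methylcyclohex-2-en-1-one (C8 ketone; 10R) | C=C([C@@H]1[C@@H](O[Si](C)(C)C(C)(C)C)C=C(C)C(=O)C1)C(=O)C[C@@H](O)C(C)(C)O | intermediate
15 | (4S,5R)-4-(tert-butyldimethylsilyloxy)-2-methyl-5-[(3S,5R)-3,5,6-trihydroxy-6-methylhept-1-en-2-yl]cyclohex-2-en-1-one (syn-8,10-triol; 8S,10R) | C=C([C@@H]1[C@@H](O[Si](C)(C)C(C)(C)C)C=C(C)C(=O)C1)[C@H](C[C@@H](O)C(C)(C)O)O | intermediate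
16 | C10 p-toluenesulfonate of 15 (4S,5R,8S,10R) | C=C([C@@H]1[C@@H](O[Si](C)(C)C(C)(C)C)C=C(C)C(=O)C1)[C@H](C[C@@H](OS(=O)(=O)c1ccc(C)cc1)C(C)(C)O)O | intermediate
17 | (4S,5R)-4-(tert-butyldimethylsilyloxy)-5-{(3S)-4-[(2S)-3,3-dimethyloxiran-2-yl]-3-hydroxybut-1-en-2-yl}-2-methylcyclohex-2-en-1-one (hydroxy epoxide; 8S,10S) | C=C([C@@H]1[C@@H](O[Si](C)(C)C(C)(C)C)C=C(C)C(=O)C1)[C@H](C[C@@H]1OC1(C)C)O | intermediate
18 | C8 angelate of 17 (4S,5R,8S,10S) | C=C([C@@H]1[C@@H](O[Si](C)(C)C(C)(C)C)C=C(C)C(=O)C1)[C@H](C[C@@H]1OC1(C)C)OC(=O)/C(C)=C\C | intermediate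
19 | C1 tert-butyldimethylsilyl dienol ether of 18 (double bonds C1=C6 and C2=C3; 4S,5R,8S,10S) | C=C([C@@H]1[C@@H](O[Si](C)(C)C(C)(C)C)C=C(C)C(O[Si](C)(C)C(C)(C)C)=C1)[C@H](C[C@@H]1OC1(C)C)OC(=O)/C(C)=C\C | intermediate
20 | C3/C6 endoperoxide of 19 (2,3-dioxabicyclo[2.2.2]oct-5-ene; O–O bridge on the face of C4–OTBS, anti to the side chain; 8S,10S) | C=C([C@@H]1[C@@H](O[Si](C)(C)C(C)(C)C)[C@@H]2C(C)=C(O[Si](C)(C)C(C)(C)C)[C@H]1OO2)[C@H](C[C@@H]1OC1(C)C)OC(=O)/C(C)=C\C | intermediate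
21 | cis-3,6-diol C1 silyl enol ether (3S,4R,5S,6S,8S,10S) | C=C([C@@H]1[C@@H](O[Si](C)(C)C(C)(C)C)[C@@H](O)C(C)=C(O[Si](C)(C)C(C)(C)C)[C@H]1O)[C@H](C[C@@H]1OC1(C)C)OC(=O)/C(C)=C\C | intermediate
22 | 3,6,8-tris-angelate C1 silyl enol ether (3S,4R,5S,6S,8S,10S) | C=C([C@@H]1[C@@H](O[Si](C)(C)C(C)(C)C)[C@@H](OC(=O)/C(C)=C\C)C(C)=C(O[Si](C)(C)C(C)(C)C)[C@H]1OC(=O)/C(C)=C\C)[C@H](C[C@@H]1OC1(C)C)OC(=O)/C(C)=C\C | intermediate
23 | C1/C2 silyloxy epoxide of 22 (epoxide oxygen anti to the C3 and C6 angelates) | C=C([C@@H]1[C@@H](O[Si](C)(C)C(C)(C)C)[C@@H](OC(=O)/C(C)=C\C)[C@]2(C)O[C@]2(O[Si](C)(C)C(C)(C)C)[C@H]1OC(=O)/C(C)=C\C)[C@H](C[C@@H]1OC1(C)C)OC(=O)/C(C)=C\C | intermediate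
24 | 4-O-TBS ether of the target (2S,3R,4R,5S,6S,8S,10S) | C=C([C@@H]1[C@@H](O[Si](C)(C)C(C)(C)C)[C@@H](OC(=O)/C(C)=C\C)[C@](C)(O)C(=O)[C@H]1OC(=O)/C(C)=C\C)[C@H](C[C@@H]1OC1(C)C)OC(=O)/C(C)=C\C | intermediate
25 | CNP0145026.1 (2S,3R,4R,5R,6S,8S,10S under the locants above) | C=C([C@@H]1[C@@H](O)[C@@H](OC(=O)/C(C)=C\C)[C@](C)(O)C(=O)[C@H]1OC(=O)/C(C)=C\C)[C@H](C[C@@H]1OC1(C)C)OC(=O)/C(C)=C\C | target

## Step count and risks

Total step count: 14. Longest linear sequence: 13 steps (1 → 25, steps 1–4 and 6–14); fragment 8 takes one step.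

**Step 12 (second photooxygenation).** The face choice rests on the C5 side chain outweighing the bulky C4 silyl ether on the other face, and the silyloxy endoperoxide can fragment by β-elimination. The fallback replaces steric control by hydrogen-bond direction from a free C4 hydroxyl. It sets out from 18: HF·pyridine removes the C4 silyl group to give the 4-hydroxy enone F1; Me3SiCl/imidazole gives the C4 trimethylsilyl ether F2; LiN(SiMe3)2/t-BuMe2SiCl gives the silyl dienol ether F3; K2CO3/MeOH at 0 °C cleaves only the alkyl trimethylsilyl ether to give the hydroxy dienol ether F4. Singlet oxygen in CCl4 then adds syn to the free allylic hydroxyl, which is also the face anti to the side chain, to give the hydroxy endoperoxide F5. Silylation with t-BuMe2SiOTf/2,6-lutidine at −78 °C brings the sequence back to the route at 20.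

**Step 6 (fragment coupling).** Forming an allylic Grignard reagent next to a labile silyl dienol ether risks Wurtz coupling and loss of the mask. The fallback masks the ketone by reduction instead. It sets out from 6: NaBH4/CeCl3 gives the allylic alcohol F6; Et3SiCl/imidazole gives the triethylsilyl ether F7; Mg gives the Grignard reagent F8; CuI-catalysed opening of 8 gives the coupled alcohol F9; PPTS/MeOH removes the triethylsilyl and trimethylsilyl groups to give the triol F10. MnO2 oxidises only the allylic C1 alcohol and returns to the route at 12.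

**Step 8 (syn reduction).** Borohydride may add 1,4 to the α-methylene ketone or touch the ring enone. The fallback uses internal hydride delivery and corrects C8 by inversion. It sets out from 14: Me4NBH(OAc)3 in MeCN/AcOH at −30 °C reduces only the hydroxy-directed ketone, strictly 1,2, to the anti-triol F11; Bu2SnO-catalysed tosylation gives the C10 tosylate F12, and K2CO3/MeOH closes it to the (8R)-hydroxy epoxide F13. Mitsunobu esterification with angelic acid (PPh3, diisopropyl azodicarboxylate) inverts C8 and installs the ester, returning to the route at 18.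

## Further compounds

F1 | step 12 | 4-hydroxy enone, 18 without the C4 silyl group (4S,5R,8S,10S) | C=C([C@@H]1[C@@H](O)C=C(C)C(=O)C1)[C@H](C[C@@H]1OC1(C)C)OC(=O)/C(C)=C\C
F2 | step 12 | C4 trimethylsilyl ether of F1 | C=C([C@@H]1[C@@H](O[Si](C)(C)C)C=C(C)C(=O)C1)[C@H](C[C@@H]1OC1(C)C)OC(=O)/C(C)=C\C
F3 | step 12 | C1 tert-butyldimethylsilyl dienol ether of F2 | C=C([C@@H]1[C@@H](O[Si](C)(C)C)C=C(C)C(O[Si](C)(C)C(C)(C)C)=C1)[C@H](C[C@@H]1OC1(C)C)OC(=O)/C(C)=C\C
F4 | step 12 | C4-hydroxy dienol ether (F3 without the trimethylsilyl group) | C=C([C@@H]1[C@@H](O)C=C(C)C(O[Si](C)(C)C(C)(C)C)=C1)[C@H](C[C@@H]1OC1(C)C)OC(=O)/C(C)=C\C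
F5 | step 12 | C4-hydroxy C3/C6 endoperoxide (O–O bridge syn to C4–OH) | C=C([C@@H]1[C@@H](O)[C@@H]2C(C)=C(O[Si](C)(C)C(C)(C)C)[C@H]1OO2)[C@H](C[C@@H]1OC1(C)C)OC(=O)/C(C)=C\C
F6 | step 6 | (1R,4S,5R)-4-(tert-butyldimethylsilyloxy)-5-(3-chloroprop-1-en-2-yl)-2-methylcyclohex-2-en-1-ol | C=C(CCl)[C@@H]1[C@@H](O[Si](C)(C)C(C)(C)C)C=C(C)[C@H](O)C1
F7 | step 6 | C1 triethylsilyl ether of F6 | C=C(CCl)[C@@H]1[C@@H](O[Si](C)(C)C(C)(C)C)C=C(C)[C@H](O[Si](CC)(CC)CC)C1
F8 | step 6 | allylmagnesium chloride from F7 | C=C(C[Mg]Cl)[C@@H]1[C@@H](O[Si](C)(C)C(C)(C)C)C=C(C)[C@H](O[Si](CC)(CC)CC)C1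
F9 | step 6 | coupled alcohol (C1–OSiEt3, C11–OSiMe3; 10R) | C=C([C@@H]1[C@@H](O[Si](C)(C)C(C)(C)C)C=C(C)[C@H](O[Si](CC)(CC)CC)C1)CC[C@@H](O)C(C)(C)O[Si](C)(C)C
F10 | step 6 | C1,C10,C11-triol (1R,4S,5R,10R) | C=C([C@@H]1[C@@H](O[Si](C)(C)C(C)(C)C)C=C(C)[C@H](O)C1)CC[C@@H](O)C(C)(C)O
F11 | step 8 | anti-8,10-triol (4S,5R,8R,10R) | C=C([C@@H]1[C@@H](O[Si](C)(C)C(C)(C)C)C=C(C)C(=O)C1)[C@@H](C[C@@H](O)C(C)(C)O)O
F12 | step 8 | C10 p-toluenesulfonate of F11 | C=C([C@@H]1[C@@H](O[Si](C)(C)C(C)(C)C)C=C(C)C(=O)C1)[C@@H](C[C@@H](OS(=O)(=O)c1ccc(C)cc1)C(C)(C)O)O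
F13 | step 8 | (8R)-hydroxy epoxide, C8 epimer of 17 (4S,5R,8R,10S) | C=C([C@@H]1[C@@H](O[Si](C)(C)C(C)(C)C)C=C(C)C(=O)C1)[C@@H](C[C@@H]1OC1(C)C)O
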